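**Retrosynthetic overview**

1. The strategy rests on the ether oxygen that joins C4' (ring B) of the (2S)-flavanone to C3 of the flavone. If the flavone pyranone (ring C) is opened at O1–C2, this C3 is the central carbon of a 1-(2-hydroxyaryl)-3-aryl-1,3-diketone, so it can be delivered as a diacyl carbene.
2. Disconnections: C3–O4' (rhodium carbene insertion into the 4'-O–H of intact (2S)-sakuranetin) and O1–C2 (acid cyclodehydration). Ring C of the flavone is the only ring made and is made last; both flavanone rings and the C2 centre come unchanged from (2S)-naringenin.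
3. The carbene precursor is a tetraacetylated 2-diazo-1,3-diaryl-1,3-diketone, made from 4'-acetoxyacetophenone and 2,4,6-triacetoxybenzoyl chloride by magnesium-mediated soft enolisation and diazo transfer. Acetates are chosen because they are poor donors towards the carbene and are removed in the acid stage.
4. (2S)-Sakuranetin comes from (2S)-naringenin by Mitsunobu methylation of the 7-OH.

Key step: step 6

Assumption: commercial (2S)-naringenin is used as single-enantiomer material (enantiomeric purity to be checked by chiral HPLC before use), because its C2 centre is carried through unchanged; 4'-acetoxyacetophenone is bought as such.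

**Route**

Step 1
Reactants: 1 (2S)-naringenin
Product: 2 (2S)-sakuranetin [(2S)-5-hydroxy-2-(4-hydroxyphenyl)-7-methoxychroman-4-one]
Conditions: MeOH (1.1 equiv), PPh3, DIAD, THF, 0 °C to rt
Reagents that add atoms: methanol, CO
Why: Mitsunobu etherification alkylates phenols in order of acidity, so with about one equivalent of methanol the 7-OH (para to the C4 carbonyl) should react ahead of the 4'-OH while the hydrogen-bonded 5-OH stays inert, and the near-neutral medium should leave the base-labile C2 centre untouched.

Step 2
Reactants: 3 2,4,6-trihydroxybenzoic acid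
Product: 4 2,4,6-triacetoxybenzoic acid
Conditions: Ac2O, pyridine, DMAP (cat.), 0 °C to rt; aqueous HCl work-up
Reagents that add atoms: acetic anhydride, CC(=O)OC(C)=O
Why: DMAP-catalysed O-acetylation should cap the three phenols at low temperature, where the decarboxylation-prone acid survives, and the acidic aqueous work-up returns the free carboxylic acid.

Step 3
Reactants: 4 2,4,6-triacetoxybenzoic acid
Product: 5 2,4,6-triacetoxybenzoyl chloride
Conditions: (COCl)2, DMF (cat.), CH2Cl2, 0 °C to rt; used crude
Reagents that add atoms: oxalyl chloride, O=C(Cl)C(Cl)=O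
Why: Acid chloride formation with oxalyl chloride and catalytic DMF proceeds under conditions that aryl acetates tolerate, as in the preparation of acetylsalicyloyl chloride.

Step 4
Reactants: 5 2,4,6-triacetoxybenzoyl chloride; 6 4'-acetoxyacetophenone
Product: 7 1-(4-acetoxyphenyl)-3-(2,4,6-triacetoxyphenyl)propane-1,3-dione
Conditions: MgBr2·OEt2, i-Pr2NEt, CH2Cl2, 0 °C to rt; dilute HCl work-up
Reagents that add atoms: none
Why: Soft enolisation of the methyl ketone with MgBr2·OEt2 and a hindered amine followed by C-acylation with the acid chloride (a crossed Claisen condensation) needs no strong base, so the aryl acetates should survive, and magnesium coordination of the diketone formed should suppress a second acylation.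

Step 5
Reactants: 7 1-(4-acetoxyphenyl)-3-(2,4,6-triacetoxyphenyl)propane-1,3-dione
Product: 8 2-diazo-1-(4-acetoxyphenyl)-3-(2,4,6-triacetoxyphenyl)propane-1,3-dione
Conditions: p-ABSA (1.1 equiv), Et3N (1.2 equiv), MeCN, 0 °C
Reagents that add atoms: 4-acetamidobenzenesulfonyl azide (p-ABSA), CC(=O)Nc1ccc(cc1)S(=O)(=O)N=[N+]=[N-]
Why: Regitz diazo transfer to the amine enolate of a 1,3-diketone is fast at 0 °C and should outpace base-induced acetyl migration from the ortho acetates.

Step 6
Reactants: 2 (2S)-sakuranetin; 8 2-diazo-1-(4-acetoxyphenyl)-3-(2,4,6-triacetoxyphenyl)propane-1,3-dione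
Product: 12 target CNP0173006.1 [(2S)-sakuranetin 4'-O-(5,7,4'-trihydroxyflavon-3-yl) ether], via O–H insertion tetraacetate 9 (not isolated), via tetraphenol aryloxy diketone 10 (not isolated), via 2-hydroxyflavanone hemiketal 11 (not isolated)
Conditions: Rh2(OAc)4 (2 mol %), ClCH2CH2Cl, 70 °C, 8 (1.3 equiv) added slowly; then HCl (1.25 M in MeOH) added to the same flask, 40 °C
Reagents that add atoms: none
Why: The divalent-rhodium dimer Rh2(OAc)4 expels N2 from 8 to give an electrophilic diacyl rhodium carbene, the free 4'-OH of 2 adds to it to form an oxonium ylide, and a 1,2-proton shift gives aryloxy diketone 9, so the C3–O bond is made in a neutral medium. The closest known reaction types are the Rh2(OAc)4-catalysed O–H insertion of 2-diazo-1,3-dicarbonyl compounds into phenols and the acid cyclodehydration of 1-(2-hydroxyaryl)-1,3-diketones used to close flavones after a Baker–Venkataraman rearrangement. Methanolic HCl then transesterifies the four aryl acetates to give 10, either of the two equivalent ortho hydroxyls of the phloroglucinol ring adds 6-exo-trig to the 4-hydroxybenzoyl carbonyl to give hemiketal 11, and acid-catalysed loss of water forms the O1–C2 bond and aromatises ring C of the flavone unit. No stereocentre is created in the product: the transient centres at the diketone carbon of 9 and at C2 and C3 of 11 become sp2, and the (2S) centre of the flavanone is only carried through, because it meets neutral and acidic media and never the base that would open its C2–O1 bond by E1cB elimination. The step needs the carbene to choose the 4'-OH: the 5-OH is tied up in a hydrogen bond to C4=O, the acetate oxygens on the carbene's own aryl groups are too electron-poor to form oxonium ylides, and slow addition of 8 should keep carbene dimerisation and Wolff rearrangement in check. The direction of ring closure is fixed because only the phloroglucinol-derived ring carries ortho hydroxyls.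

**Compound list**

1 | (2S)-naringenin [(2S)-5,7-dihydroxy-2-(4-hydroxyphenyl)chroman-4-one] | Oc1cc(O)c2c(c1)O[C@H](c1ccc(O)cc1)CC2=O | starting material
2 | (2S)-sakuranetin [(2S)-5-hydroxy-2-(4-hydroxyphenyl)-7-methoxychroman-4-one] | COc1cc(O)c2c(c1)O[C@H](c1ccc(O)cc1)CC2=O | intermediate
3 | 2,4,6-trihydroxybenzoic acid | OC(=O)c1c(O)cc(O)cc1O | starting material
4 | 2,4,6-triacetoxybenzoic acid | CC(=O)Oc1cc(OC(C)=O)c(C(=O)O)c(OC(C)=O)c1 | intermediate
5 | 2,4,6-triacetoxybenzoyl chloride | CC(=O)Oc1cc(OC(C)=O)c(C(=O)Cl)c(OC(C)=O)c1 | intermediate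
6 | 4'-acetoxyacetophenone (4-acetylphenyl acetate) | CC(=O)Oc1ccc(cc1)C(C)=O | starting material
7 | 1-(4-acetoxyphenyl)-3-(2,4,6-triacetoxyphenyl)propane-1,3-dione | CC(=O)Oc1ccc(cc1)C(=O)CC(=O)c1c(OC(C)=O)cc(OC(C)=O)cc1OC(C)=O | intermediate
8 | 2-diazo-1-(4-acetoxyphenyl)-3-(2,4,6-triacetoxyphenyl)propane-1,3-dione | CC(=O)Oc1ccc(cc1)C(=O)C(=[N+]=[N-])C(=O)c1c(OC(C)=O)cc(OC(C)=O)cc1OC(C)=O | intermediate
9 | (2S)-sakuranetin 4'-O-[1-(4-acetoxyphenyl)-1,3-dioxo-3-(2,4,6-triacetoxyphenyl)propan-2-yl] ether (both epimers at the diketone carbon) | COc1cc(O)c2c(c1)O[C@H](c1ccc(OC(C(=O)c3ccc(OC(C)=O)cc3)C(=O)c3c(OC(C)=O)cc(OC(C)=O)cc3OC(C)=O)cc1)CC2=O | intermediate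
10 | (2S)-sakuranetin 4'-O-[1-(4-hydroxyphenyl)-1,3-dioxo-3-(2,4,6-trihydroxyphenyl)propan-2-yl] ether | COc1cc(O)c2c(c1)O[C@H](c1ccc(OC(C(=O)c3ccc(O)cc3)C(=O)c3c(O)cc(O)cc3O)cc1)CC2=O | intermediate
11 | (2S)-sakuranetin 4'-O-[2,5,7-trihydroxy-2-(4-hydroxyphenyl)-4-oxochroman-3-yl] ether (cyclic hemiketal, unassigned at C2 and C3 of the new ring) | COc1cc(O)c2c(c1)O[C@H](c1ccc(OC3C(=O)c4c(O)cc(O)cc4OC3(O)c3ccc(O)cc3)cc1)CC2=O | intermediate
12 | CNP0173006.1, (2S)-2-[4-[[5,7-dihydroxy-2-(4-hydroxyphenyl)-4-oxo-4H-chromen-3-yl]oxy]phenyl]-5-hydroxy-7-methoxychroman-4-one | COc1cc(O)c2c(c1)O[C@H](c1ccc(Oc3c(-c4ccc(O)cc4)oc4cc(O)cc(O)c4c3=O)cc1)CC2=O | target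

**Step count**

Total steps: 6. Longest linear sequence: 5 steps (3 → 4 → 5 → 7 → 8 → 12; steps 2 to 6).

**Steps most likely to fail**

Step 6. The diacyl carbene may be consumed by its own neighbours (attack of an ortho acetate oxygen, Wolff rearrangement to an aroylketene) or by dimerisation faster than the 4'-OH captures it. The fallback forms the C–O bond with a simpler carbene that has no ortho oxygen and adds the second aroyl group afterwards. It sets out from 2. Commercial 4-acetoxybenzoyl chloride and (trimethylsilyl)diazomethane (MeCN/THF, 0 °C) should give 2-diazo-1-(4-acetoxyphenyl)ethanone F1. Rh2(OAc)4-catalysed O–H insertion of F1 into the 4'-OH of 2 (CH2Cl2, rt to 40 °C) should give (2S)-4'-O-[2-(4-acetoxyphenyl)-2-oxoethyl]sakuranetin F2. The methylene of F2, flanked by the ketone and the aryloxy oxygen, is then C-acylated with acid chloride 5 under the MgBr2·OEt2/i-Pr2NEt soft enolisation of step 4. The chelated 5-OH, which resists even acetic anhydride in pyridine, is expected to stay unacylated by the hindered chloride. This returns to the route at 9, which is taken through the methanolic HCl stage of step 6 to 12.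

Step 4. Addition of the magnesium enolate to the doubly ortho-substituted acyl chloride may be slow, which would let O-acylation of the enolate or acetyl transfer from the aryl acetates compete. The fallback lets the hindered acyl carbon meet only a linear diazoalkane nucleophile and makes the second C–C bond at an unhindered aldehyde. It sets out from 5. (Trimethylsilyl)diazomethane (MeCN/THF, 0 °C) should give 2-diazo-1-(2,4,6-triacetoxyphenyl)ethanone F3. DBU-catalysed (10 mol %) aldol-type addition of F3 to commercial 4-acetoxybenzaldehyde in MeCN at 0 °C should give 2-diazo-3-hydroxy-3-(4-acetoxyphenyl)-1-(2,4,6-triacetoxyphenyl)propan-1-one F4. Dess–Martin oxidation of the carbinol (CH2Cl2, rt) returns to the route at 8. This path also bypasses the diazo transfer of step 5.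

Step 1. Discrimination between the 7-OH and the 4'-OH may be incomplete, so that methylation runs on to the 4'-position. The fallback blocks the 4'-OH before methylation. It sets out from 1. Ac2O in pyridine at rt should acetylate the two unchelated phenols to give (2S)-naringenin 7,4'-diacetate F5. Thiophenol and imidazole in NMP at 0 °C should remove only the 7-O-acetyl group (para to the carbonyl, the most electrophilic ester) to give (2S)-naringenin 4'-acetate F6. Mitsunobu methylation (MeOH, PPh3, DIAD, THF) of the one remaining reactive phenol should give (2S)-sakuranetin 4'-acetate F7. HCl in MeOH at rt removes the 4'-acetate and returns to the route at 2.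

**Further compounds**

F1 | step 6 | 2-diazo-1-(4-acetoxyphenyl)ethanone | CC(=O)Oc1ccc(cc1)C(=O)C=[N+]=[N-]
F2 | step 6 | (2S)-4'-O-[2-(4-acetoxyphenyl)-2-oxoethyl]sakuranetin | COc1cc(O)c2c(c1)O[C@H](c1ccc(OCC(=O)c3ccc(OC(C)=O)cc3)cc1)CC2=O
F3 | step 4 | 2-diazo-1-(2,4,6-triacetoxyphenyl)ethanone | CC(=O)Oc1cc(OC(C)=O)c(C(=O)C=[N+]=[N-])c(OC(C)=O)c1
F4 | step 4 | 2-diazo-3-hydroxy-3-(4-acetoxyphenyl)-1-(2,4,6-triacetoxyphenyl)propan-1-one (racemic) | CC(=O)Oc1ccc(cc1)C(O)C(=[N+]=[N-])C(=O)c1c(OC(C)=O)cc(OC(C)=O)cc1OC(C)=O
F5 | step 1 | (2S)-naringenin 7,4'-diacetate | CC(=O)Oc1cc(O)c2c(c1)O[C@H](c1ccc(OC(C)=O)cc1)CC2=O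
F6 | step 1 | (2S)-naringenin 4'-acetate | Oc1cc(O)c2c(c1)O[C@H](c1ccc(OC(C)=O)cc1)CC2=O
F7 | step 1 | (2S)-sakuranetin 4'-acetate | COc1cc(O)c2c(c1)O[C@H](c1ccc(OC(C)=O)cc1)CC2=O
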